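**Retrosynthetic overview**
- The dialdehyde is unmasked last from a cyclic bis(methyl acetal). The p-coumarate comes from a Heck reaction of a C1 acrylate with 4-iodophenol, and the 1β-alcohol from oxidation/axial-hydride reduction of a 1α-alcohol.
- Key disconnection: rings A and B (C4–C5, then C10–C9) form in one Fe–H-initiated radical cascade from an acyclic dienyl sulfone. The cascade ends by loss of PhSO2•, which places the alkene at C7=C8.
- The acyclic precursor comes from an asymmetric alkenylzinc addition (C1–C10 bond) of a hydrozirconated internal alkyne to 4-methylpent-4-enal. This carbinol is the only source of absolute configuration.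
- The alkyne comes from alkylation (C6–C7) of 3-[(phenylsulfonyl)methyl]furan with 1-bromobut-2-yne, followed by oxidative dimethoxylation of the furan.
- Ring order: the dihydrofuran (masked dialdehyde, from the furan) first, then ring A and ring B in the same step.

Assumption: positions are given in drimane numbering (C11 on C9, C12 on C8, C15 = methyl on C10), and 4-methylpent-4-enal (7) is taken as a catalogue compound.

**Route**

Step 1
Reactants: 1 furan-3-ylmethanol
Product: 3 3-[(phenylsulfonyl)methyl]furan, via 3-(bromomethyl)furan 2 (not isolated)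
Conditions: PBr3, Et2O, 0 °C; then PhSO2Na, DMF, rt
Reagents that add atoms: sodium benzenesulfinate, [Na+].[O-]S(=O)c1ccccc1
Why: Bromination of the furylmethyl alcohol followed by SN2 S-alkylation of the sulfinate gives the sulfone; no stereocentre is formed.

Step 2
Reactants: 3 3-[(phenylsulfonyl)methyl]furan; 4 1-bromobut-2-yne
Product: 5 rac-3-[1-(phenylsulfonyl)pent-3-yn-1-yl]furan
Conditions: n-BuLi, THF, −78 °C; then 4, −78 → 0 °C
Reagents that add atoms: none
Why: Alkylation of the α-sulfonyl carbanion (Julia-type sulfone alkylation) with the propargylic bromide forms the C6–C7 bond; the new sulfone-bearing centre is racemic and is destroyed in step 5.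

Step 3
Reactants: 5 rac-3-[1-(phenylsulfonyl)pent-3-yn-1-yl]furan
Product: 6 2,5-dimethoxy-3-[1-(phenylsulfonyl)pent-3-yn-1-yl]-2,5-dihydrofuran (diastereomer mixture)
Conditions: Br2 (1.05 equiv), Na2CO3, MeOH, −40 °C
Reagents that add atoms: methanol, CO
Why: Clauson-Kaas oxidative 2,5-dimethoxylation of the furan, which is far faster than bromine addition to the internal alkyne, masks the future dialdehyde as a cyclic bis-acetal whose ring holds C11 cis to C12; the acetal epimers converge in step 10.

Step 4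
Reactants: 6 2,5-dimethoxy-3-[1-(phenylsulfonyl)pent-3-yn-1-yl]-2,5-dihydrofuran; 7 4-methylpent-4-enal
Product: 10 (5S,6E)-9-(2,5-dimethoxy-2,5-dihydrofuran-3-yl)-2,6-dimethyl-9-(phenylsulfonyl)nona-1,6-dien-5-ol, via alkenylzirconocene chloride 8 (not isolated), via alkenyl(methyl)zinc 9 (not isolated)
Conditions: Cp2Zr(H)Cl, CH2Cl2, rt; Me2Zn, toluene, −65 °C; (+)-MIB (10 mol%), 7, −30 → 0 °C; aq. NH4Cl
Reagents that add atoms: none
Why: Wipf-type hydrozirconation/Zr-to-Zn transmetalation and amino-alcohol-catalysed alkenylzinc addition: syn Zr–H addition puts Zr on the methyl-bearing alkyne carbon, which fixes the E-trisubstituted alkene, and (+)-MIB directs Re-face attack on the aldehyde to set the (S)-carbinol (drimane C1).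

Step 5
Reactants: 10 (5S,6E)-9-(2,5-dimethoxy-2,5-dihydrofuran-3-yl)-2,6-dimethyl-9-(phenylsulfonyl)nona-1,6-dien-5-ol
Product: 11 1α-hydroxy-11,12-epoxy-11,12-dimethoxydrim-7-ene (5α-H, 9α-H, 10β-CH3; acetal epimers)
Conditions: Fe(acac)3 (30 mol%), PhSi(OiPr)H2 (3 equiv), THF (0.01 M), Ar, 40 °C
Reagents that add atoms: none
Why: Proposed new method: Fe–H hydrogen-atom transfer (Mukaiyama/Baran-type) to the 1,1-disubstituted alkene gives the tertiary C4 radical, which closes ring A by 6-endo attack on C5 and then ring B by 6-endo attack of the tertiary C10 radical on C9 of the dihydrofuran alkene through a chair–chair transition state (trans fusion from the E-alkene, C11 equatorial because the dihydrofuran ring holds it trans to C7, and the C1 hydroxyl pseudo-axial to avoid A(1,2) strain with the C10 methyl, so the (S)-carbinol dictates the 5S,9R,10S framework), after which the β-sulfonyl C8 radical expels PhSO2• to put the alkene at C7=C8 and the sulfonyl radical is reduced by Fe(II)/silane; the closest known reactions are Fe- and Co-hydride-initiated radical polyene bicyclizations and radical allylations with allyl sulfones.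

Step 6
Reactants: 11 1α-hydroxy-11,12-epoxy-11,12-dimethoxydrim-7-ene
Product: 12 11,12-epoxy-11,12-dimethoxydrim-7-en-1-one
Conditions: TPAP (5 mol%), NMO, 4 Å MS, CH2Cl2, rt
Reagents that add atoms: none
Why: Ley–Griffith oxidation of the axial alcohol under neutral conditions spares the acetal and erases the relay stereocentre at C1; C10 is quaternary, so nothing can epimerise.

Step 7
Reactants: 12 11,12-epoxy-11,12-dimethoxydrim-7-en-1-one
Product: 13 1β-hydroxy-11,12-epoxy-11,12-dimethoxydrim-7-ene
Conditions: NaBH4, CeCl3·7H2O, MeOH, −78 → −20 °C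
Reagents that add atoms: none
Why: Luche reduction: the small hydride attacks C1 along the axial α trajectory (the β face is screened by the axial C10 methyl, as in 1-oxo-5α-steroids) and gives the equatorial 1β-alcohol.

Step 8
Reactants: 13 1β-hydroxy-11,12-epoxy-11,12-dimethoxydrim-7-ene; 14 acryloyl chloride
Product: 15 1β-acryloyloxy-11,12-epoxy-11,12-dimethoxydrim-7-ene
Conditions: iPr2NEt, DMAP (cat.), CH2Cl2, 0 °C → rt
Reagents that add atoms: none
Why: DMAP-catalysed acylation with a small, reactive acyl chloride esterifies the hindered equatorial alcohol with retention at C1.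

Step 9
Reactants: 15 1β-acryloyloxy-11,12-epoxy-11,12-dimethoxydrim-7-ene; 16 4-iodophenol
Product: 17 1β-[(E)-4-hydroxycinnamoyloxy]-11,12-epoxy-11,12-dimethoxydrim-7-ene
Conditions: Pd(OAc)2 (5 mol%), P(o-tol)3, Et3N, MeCN, 80 °C
Reagents that add atoms: none
Why: Mizoroki–Heck arylation of the acrylate (syn insertion, syn β-hydride elimination) gives the E-cinnamate; the free phenol is tolerated and the trisubstituted C7=C8 alkene is inert.

Step 10
Reactants: 17 1β-[(E)-4-hydroxycinnamoyloxy]-11,12-epoxy-11,12-dimethoxydrim-7-ene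
Product: 18 1β-[(E)-p-coumaroyloxy]polygodial, (1R,5S,9R,10S)
Conditions: p-TsOH·H2O (cat.), acetone–H2O (9:1), rt
Reagents that add atoms: water, O
Why: Acid-catalysed hydrolysis of the 2,5-dimethoxytetrahydrofuran releases the 1,4-dialdehyde without base, so the base-labile C9 centre is not touched.

**Compound list**
1 | furan-3-ylmethanol | OCc1ccoc1 | starting material
2 | 3-(bromomethyl)furan (formed in situ) | BrCc1ccoc1 | intermediate
3 | 3-[(phenylsulfonyl)methyl]furan | O=S(=O)(Cc1ccoc1)c1ccccc1 | intermediate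
4 | 1-bromobut-2-yne | CC#CCBr | starting material
5 | rac-3-[1-(phenylsulfonyl)pent-3-yn-1-yl]furan | CC#CCC(c1ccoc1)S(=O)(=O)c1ccccc1 | intermediate
6 | 2,5-dimethoxy-3-[1-(phenylsulfonyl)pent-3-yn-1-yl]-2,5-dihydrofuran (mixture at the sulfone carbon and both acetal carbons) | CC#CCC(C1=CC(OC)OC1OC)S(=O)(=O)c1ccccc1 | intermediate
7 | 4-methylpent-4-enal | C=C(C)CCC=O | starting material
8 | chlorobis(cyclopentadienyl)[(2E)-5-(2,5-dimethoxy-2,5-dihydrofuran-3-yl)-5-(phenylsulfonyl)pent-2-en-2-yl]zirconium (formed in situ) | C/C(=C\CC(C1=CC(OC)OC1OC)S(=O)(=O)c1ccccc1)[Zr](Cl)(C1C=CC=C1)C1C=CC=C1 | intermediate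
9 | methyl[(2E)-5-(2,5-dimethoxy-2,5-dihydrofuran-3-yl)-5-(phenylsulfonyl)pent-2-en-2-yl]zinc (formed in situ) | C/C(=C\CC(C1=CC(OC)OC1OC)S(=O)(=O)c1ccccc1)[Zn]C | intermediate
10 | (5S,6E)-9-(2,5-dimethoxy-2,5-dihydrofuran-3-yl)-2,6-dimethyl-9-(phenylsulfonyl)nona-1,6-dien-5-ol (epimeric at C9 and the acetal carbons) | C=C(C)CC[C@H](O)/C(C)=C/CC(C1=CC(OC)OC1OC)S(=O)(=O)c1ccccc1 | intermediate
11 | 1α-hydroxy-11,12-epoxy-11,12-dimethoxydrim-7-ene, (1S,5S,9R,10S), acetal epimers | CC1(C)CC[C@H](O)[C@]2(C)[C@@H](C(OC)O3)C(C3OC)=CC[C@@H]12 | intermediate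
12 | 11,12-epoxy-11,12-dimethoxydrim-7-en-1-one (5α-H, 9α-H, 10β-CH3), acetal epimers | CC1(C)CCC(=O)[C@]2(C)[C@@H](C(OC)O3)C(C3OC)=CC[C@@H]12 | intermediate
13 | 1β-hydroxy-11,12-epoxy-11,12-dimethoxydrim-7-ene, (1R,5S,9R,10S), acetal epimers | CC1(C)CC[C@@H](O)[C@]2(C)[C@@H](C(OC)O3)C(C3OC)=CC[C@@H]12 | intermediate
14 | acryloyl chloride | C=CC(Cl)=O | starting material
15 | 1β-acryloyloxy-11,12-epoxy-11,12-dimethoxydrim-7-ene, acetal epimers | CC1(C)CC[C@@H](OC(=O)C=C)[C@]2(C)[C@@H](C(OC)O3)C(C3OC)=CC[C@@H]12 | intermediate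
16 | 4-iodophenol | Oc1ccc(I)cc1 | starting material
17 | 1β-[(E)-4-hydroxycinnamoyloxy]-11,12-epoxy-11,12-dimethoxydrim-7-ene, acetal epimers | CC1(C)CC[C@@H](OC(=O)/C=C/c4ccc(O)cc4)[C@]2(C)[C@@H](C(OC)O3)C(C3OC)=CC[C@@H]12 | intermediate
18 | 1β-[(E)-p-coumaroyloxy]polygodial, (1R,5S,9R,10S)-drim-7-ene-11,12-dial 1-O-(E)-4-hydroxycinnamate | CC1(C)CC[C@@H](OC(=O)/C=C/c2ccc(O)cc2)[C@]2(C)[C@@H](C=O)C(C=O)=CC[C@@H]12 | target

**Step count:** 10 steps in total; longest linear sequence 10 steps (1 → 18).

**Three steps most likely to fail**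

Step 5 (radical bicyclization). The cascade is untested in this form. The weakest point is the facial control by the C1 hydroxyl: the pseudo-axial preference is a conformational argument, and the selectivity may be modest (the minor diastereomer is separable) or even reversed. Premature reduction of the C10 radical is a second risk. Fallback, setting out from 6 and returning at 13: step 4 is run with (−)-MIB to give (5R,6E)-9-(2,5-dimethoxy-2,5-dihydrofuran-3-yl)-2,6-dimethyl-9-(phenylsulfonyl)nona-1,6-dien-5-ol F1. If the hydroxyl in fact sits pseudo-equatorial, the same cascade on F1 gives 13 directly, so the C1 centre is transferred instead of relayed through the ketone and steps 6 and 7 drop out.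

Step 4 (hydrozirconation and asymmetric alkenylzinc addition). Enantioselectivity with an unbranched aldehyde may be insufficient, and the sulfone and acetal may interfere with the zinc step. Fallback, setting out from 6 and 7 and returning at 10: the same hydrozirconation/zinc exchange without ligand gives (6E)-9-(2,5-dimethoxy-2,5-dihydrofuran-3-yl)-2,6-dimethyl-9-(phenylsulfonyl)nona-1,6-dien-5-ol as both C5 epimers F2. MnO2 oxidises this allylic alcohol to (6E)-9-(2,5-dimethoxy-2,5-dihydrofuran-3-yl)-2,6-dimethyl-9-(phenylsulfonyl)nona-1,6-dien-5-one F3. (R)-Me-CBS/catecholborane reduction (alkenyl as the large group) then sets the carbinol by reagent control and gives 10.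

Step 9 (Heck reaction on the hindered acrylate). The phenoxide may add to the acrylate, and the ammonium iodide may ionise the allylic acetal at 80 °C. Fallback, setting out from 13 and returning at 17: the cinnamate is made first and attached whole. 16 and acrylic acid F4 are joined by a Heck reaction to (E)-4-hydroxycinnamic acid F5, which Ac2O/pyridine converts to (E)-4-acetoxycinnamic acid F6. Yamaguchi esterification of 13 with F6 gives 1β-[(E)-4-acetoxycinnamoyloxy]-11,12-epoxy-11,12-dimethoxydrim-7-ene F7. Catalytic K2CO3 in MeOH at 0 °C removes the phenolic acetate and gives 17.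

Further compounds
F1 | step 5 | (5R,6E)-9-(2,5-dimethoxy-2,5-dihydrofuran-3-yl)-2,6-dimethyl-9-(phenylsulfonyl)nona-1,6-dien-5-ol | C=C(C)CC[C@@H](O)/C(C)=C/CC(C1=CC(OC)OC1OC)S(=O)(=O)c1ccccc1
F2 | step 4 | (6E)-9-(2,5-dimethoxy-2,5-dihydrofuran-3-yl)-2,6-dimethyl-9-(phenylsulfonyl)nona-1,6-dien-5-ol as both C5 epimers | C=C(C)CCC(O)/C(C)=C/CC(C1=CC(OC)OC1OC)S(=O)(=O)c1ccccc1
F3 | step 4 | (6E)-9-(2,5-dimethoxy-2,5-dihydrofuran-3-yl)-2,6-dimethyl-9-(phenylsulfonyl)nona-1,6-dien-5-one | C=C(C)CCC(=O)/C(C)=C/CC(C1=CC(OC)OC1OC)S(=O)(=O)c1ccccc1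
F4 | step 9 | acrylic acid | C=CC(=O)O
F5 | step 9 | (E)-4-hydroxycinnamic acid | O=C(O)/C=C/c1ccc(O)cc1
F6 | step 9 | (E)-4-acetoxycinnamic acid | CC(=O)Oc1ccc(/C=C/C(=O)O)cc1
F7 | step 9 | 1β-[(E)-4-acetoxycinnamoyloxy]-11,12-epoxy-11,12-dimethoxydrim-7-ene | CC1(C)CC[C@@H](OC(=O)/C=C/c4ccc(OC(C)=O)cc4)[C@]2(C)[C@@H](C(OC)O3)C(C3OC)=CC[C@@H]12
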